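(The rate constants are those of an exercise; the run is a simulation.)

Work in molar per minute: gas passes into solution as reagent at k3·(csat − [reagent]), and that is the rate to set against what substrate can take up.

| flask | substrate | gas | time |
|---|---|---|---|
| dusk | 0.15 M | 180 mM (held) | 80 min |
| winter | 0.30 M | 180 mM (held) | 80 min |
| noon | 0.60 M | 180 mM (held) | 80 min |
| dawn | 1.2 M | 180 mM (held) | 80 min |
| midnight | 2.5 M | 180 mM (held) | 80 min |

    substrate + target ⇌ idle adduct, settled at all times (K1 = 4.2 M⁻¹)
    substrate + reagent ⇌ target + released group (K2 = 0.789, k2 = 0.143 M⁻¹ min⁻¹)
    gas ⇌ reagent, rate k3*(csat - [reagent]) (k3 = 0.00888 min⁻¹, csat = 180 mM)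
    released group → by-product carried off (k4 = 0.00785 min⁻¹)

- a species is counted by the substrate in it: one idle adduct counts as two
- amounts and yields of target count idle adduct too
- at the start none of reagent is dissolved
- in an amount of target, one idle adduct counts as one target
- the concentration of target that is asked is that of its free form alone
- "hardly changes" means that all values lie within two and a half points (for a concentration: within two and a half percent of the largest)
- run time (dusk): 80 min

* [target] (only what is free in solution) at the end for dusk, winter, noon, dawn, midnight, in this order
* how the row runs (hardly changes / falls all the way / rises all the way / falls, then rises / rises, then falls)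

Take midnight first. At midnight substrate uses up reagent within a lag 1/(k2·[substrate]) of 2.80 min, short against the run, so reagent sits on a low plateau b = k3·csat/(k2·[substrate]). Transfer is then the rate-limiting step of the midnight flask. Replace its curve by its mean, and total target becomes G = k3·csat·t. The fast balance divides this by a lock factor, 1 + K1·[substrate], giving free target F = G/(1 + K1·[substrate]).

Ask first which numbers F needs. Know k3, csat and the time well, since they enter in direct proportion. Know K1 nearly as well: F moves by 0.913 of any percentage error in it. Know k2, K2 and k4 roughly, since they reach F through the standing reagent, and b at midnight is 0.00447 M, or 2.48% of csat.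

Now reckon midnight: G is 0.128 M, and F, supply divided by lock factor at the charged substrate, is 0.0111 M: the paced free target. Check the error of the mean. At midnight falling substrate lifts F by about 9.34%, while the reagent gap and the reagent still dissolved lower it by about 5.98%, so the two partly cancel. Stop before dusk, where b would be 41.4% of csat; my reckoning gives no rising arm.

The forecast gives 0.031 M, 0.036 M, 0.03 M, 0.021 M and 0.0113 M, so the row rises, then falls, and of the high charges it says that “the adduct locks target away”. Its midnight value differs slightly from mine.

The simulation gives 0.0313 M, 0.0362 M, 0.0316 M, 0.0209 M and 0.0113 M, and the row rises, then falls. Midnight reads 0.0113 M against F of 0.0111 M, and dawn reads 0.0209 M against 0.0212 M from the same division. Set reagent against csat at the end: midnight holds 0.00528 M, while dusk holds 0.0588 M, a third of csat. At dusk reagent is still made 1.80 times faster than it is used up, each step taken net, after 80.0 min.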